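**Retrosynthetic overview** (ring A = C1, C2, C3, C4, C5, C9; ring B = C1, C9, C5, C6, C7, C8; target locants are used for every intermediate)
1. The target ⇐ alkene 36 by C6‑OH‑directed epoxidation of C7=C8 (last step) ⇐ amine 27 + (E)‑7‑oxododec‑2‑enoic acid 34 (from δ‑valerolactone) by amide coupling.
2. Feature used: in ring B the C6 carbinol sits next to the C7–C8 epoxide, an allylic‑alcohol retron; cutting C6–C7 leaves ring A with a (Z)‑2‑iodovinyl arm on C1 and a formyl group on C5, with C9 carried as a carbinol cis to the formyl group.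
3. Ring B ⇐ intramolecular Nozaki–Hiyama–Kishi closure of ring‑A aldehyde 23 (C6–C7 bond, C6 stereocentre).
4. 23 ⇐ C9 ketone 14 (C5 dimethoxymethylation, C1‑OH‑directed reduction, alkyne to Z‑iodoalkene) ⇐ C1 ketone 8 (ethynyl addition under a bridged C4/C9 carbonate) ⇐ meso diol 2 (enantioselective monosilylation, iodocarbonate cyclisation for C4–O, azide inversion for C3–N) ⇐ cyclohexa‑1,4‑diene.
5. Ring order: ring A is present from the start; ring B closes in step 18; the epoxide is formed in step 28.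

Key step: step 18

Remark (assumption): the catalyst enantiomer named in step 2 is taken to give the (1S,6R) monosilyl ether; if its sense of induction is the reverse, its mirror image is used.

Step 1
Reactants: 1 cyclohexa‑1,4‑diene
Product: 2 cis‑cyclohex‑4‑ene‑1,2‑diol (meso)
Conditions: K2OsO4·2H2O (0.5 mol%), NMO (1.0 equiv), acetone/H2O, 0 °C to rt; 1 in twofold excess
Reagents that add atoms: N‑methylmorpholine N‑oxide, C[N+]1([O-])CCOCC1; water, O
Why: Osmium‑catalysed syn‑dihydroxylation with an N‑oxide reoxidant adds both hydroxyls to one face of one alkene, and the excess of diene should hold the reaction at the meso cis‑diol.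

Step 2
Reactants: 2 cis‑cyclohex‑4‑ene‑1,2‑diol
Product: 3 (1S,6R)‑6‑[(tert‑butyldimethylsilyl)oxy]cyclohex‑3‑en‑1‑ol (C1–OTBS and C9–OH cis)
Conditions: TBSCl, i‑Pr2NEt, (S)‑N‑[(R)‑3,3‑dimethylbutan‑2‑yl]‑3,3‑dimethyl‑2‑{[(1‑methyl‑1H‑imidazol‑2‑yl)methyl]amino}butanamide (30 mol%), THF, −40 °C
Reagents that add atoms: tert‑butyldimethylsilyl chloride, CC(C)(C)[Si](C)(C)Cl
Why: Catalytic enantioselective monosilylation (desymmetrisation) of a meso 1,2‑diol by the chiral imidazole amide differentiates the enantiotopic hydroxyls and sets the absolute configuration of the carbinol carbon that becomes C9 (S), from which all later stereocentres are relayed.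

Step 3
Reactants: 3 monosilyl ether
Product: 4 tert‑butyl (1S,6R)‑6‑[(tert‑butyldimethylsilyl)oxy]cyclohex‑3‑en‑1‑yl carbonate
Conditions: Boc2O, DMAP (10 mol%), MeCN, rt
Reagents that add atoms: di‑tert‑butyl dicarbonate, CC(C)(C)OC(=O)OC(=O)OC(C)(C)C
Why: DMAP‑catalysed acylation of the free secondary alcohol gives the homoallylic tert‑butyl carbonate that serves as the internal oxygen nucleophile.

Step 4
Reactants: 4 Boc carbonate
Product: 5 6‑[(tert‑butyldimethylsilyl)oxy]‑8‑iodo‑2,4‑dioxabicyclo[3.3.1]nonan‑3‑one (C9–O/C4–O carbonate; C1–O, C9–O, C4–O all cis; iodine on C3 trans to C4–O)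
Conditions: IBr, toluene/CH2Cl2, −78 °C; aq. Na2S2O3/NaHCO3
Reagents that add atoms: iodine monobromide, IBr
Why: Iodocarbonate cyclisation: the carbonate carbonyl oxygen on C9 opens the iodonium ion at C4 in a 6‑exo, trans‑diaxial (Fürst–Plattner) manner with loss of the tert‑butyl group, so C4–O is delivered cis to C9–O and iodine lands on C3 anti to it.

Step 5
Reactants: 5 iodocarbonate
Product: 6 8‑azido‑6‑[(tert‑butyldimethylsilyl)oxy]‑2,4‑dioxabicyclo[3.3.1]nonan‑3‑one (C3–N3 cis to C4–O)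
Conditions: NaN3, DMF, 60 °C
Reagents that add atoms: sodium azide, [Na+].[N-]=[N+]=[N-]
Why: SN2 displacement of the axial secondary iodide by azide inverts C3 and places nitrogen cis to the C4 oxygen; azide is a weak base, which should limit E2.

Step 6
Reactants: 6 azido silyl ether
Product: 7 8‑azido‑6‑hydroxy‑2,4‑dioxabicyclo[3.3.1]nonan‑3‑one
Conditions: HF·pyridine, pyridine/THF, 0 °C to rt
Reagents that add atoms: none
Why: Fluoride‑mediated silyl ether cleavage under buffered, non‑basic conditions frees the C1 hydroxyl without forming an alkoxide that could attack the neighbouring carbonate.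

Step 7
Reactants: 7 azido alcohol
Product: 8 8‑azido‑2,4‑dioxabicyclo[3.3.1]nonane‑3,6‑dione (C1 ketone)
Conditions: DMP (1,1,1‑triacetoxy‑1,1‑dihydro‑1,2‑benziodoxol‑3(1H)‑one), NaHCO3, CH2Cl2, 0 °C to rt
Reagents that add atoms: none
Why: Dess–Martin oxidation of the secondary alcohol gives the C1 ketone under near‑neutral conditions that spare the beta‑azido ketone and the carbonate, and C9 cannot epimerise because it is a bridgehead of the bicyclic carbonate.

Step 8
Reactants: 8 azido ketone; 9 ethynylmagnesium bromide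
Product: 10 8‑azido‑6‑ethynyl‑6‑hydroxy‑2,4‑dioxabicyclo[3.3.1]nonan‑3‑one (C1–OH cis to C9–O, C4–O and C3–N; ethynyl on the opposite face)
Conditions: CeCl3 (anhydrous), THF, −78 °C; AcOH quench at −78 °C
Reagents that add atoms: none
Why: 1,2‑Addition of the organocerium reagent to the ketone: the bridged carbonate locks ring A as a chair with the C9 and C4 oxygens axial on the lower face, so the small nucleophile should attack axially from the open upper face anti to the alpha C9–O bond (Felkin–Anh), which sets C1 with its hydroxyl on the lower face.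

Step 9
Reactants: 10 ethynyl carbinol
Product: 12 5‑azido‑6‑[(tert‑butyldimethylsilyl)oxy]‑3a‑ethynylhexahydro‑1,3‑benzodioxol‑2‑one (C1/C9 cis‑fused carbonate; C4–OTBS), via rearranged sodium alkoxide 11 (not isolated)
Conditions: NaN(SiMe3)2 (1.05 equiv), THF, −78 to 0 °C; then TBSCl, 0 °C
Reagents that add atoms: tert‑butyldimethylsilyl chloride, CC(C)(C)[Si](C)(C)Cl
Why: Base‑induced intramolecular transcarbonation (carbonate migration): the tertiary C1 alkoxide attacks the bridged carbonate to give the cis‑fused five‑membered C1/C9 carbonate and the secondary C4 alkoxide, and only this unhindered alkoxide is silylated quickly by TBSCl, so the C4 and C9 oxygens are told apart.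

Step 10
Reactants: 12 cyclic carbonate
Product: 13 5‑azido‑4‑[(tert‑butyldimethylsilyl)oxy]‑1‑ethynylcyclohexane‑1,2‑diol (C1–OH, C9–OH, C4–O, C3–N all cis)
Conditions: K2CO3 (0.2 equiv), MeOH, 0 °C to rt
Reagents that add atoms: none
Why: Base‑catalysed methanolysis (transesterification) of the cyclic carbonate releases the C1/C9 diol, while silyl ether, azide and alkyne are untouched.

Step 11
Reactants: 13 azido diol
Product: 14 4‑azido‑5‑[(tert‑butyldimethylsilyl)oxy]‑2‑ethynyl‑2‑hydroxycyclohexan‑1‑one (C9 ketone)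
Conditions: IBX (2‑iodoxybenzoic acid), DMSO, rt
Reagents that add atoms: none
Why: IBX oxidation of the only secondary alcohol gives the alpha‑hydroxy ketone, since IBX oxidises 1,2‑diols without C–C cleavage and the tertiary hydroxyl cannot be oxidised.

Step 12
Reactants: 14 alpha‑hydroxy ketone
Product: 17 4‑azido‑5‑[(tert‑butyldimethylsilyl)oxy]‑6‑(dimethoxymethyl)‑2‑ethynyl‑2‑hydroxycyclohexan‑1‑one (C5 substituent trans to C4–O), via bis‑silyl enol ether 15 (not isolated), via trimethylsilyl ether 16 (not isolated)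
Conditions: TMSOTf, Et3N, CH2Cl2, 0 °C; pentane, filtration, concentration; HC(OMe)3, TMSOTf (10 mol%), CH2Cl2, −78 °C; citric acid, MeOH, 0 °C
Reagents that add atoms: trimethyl orthoformate, COC(OC)OC
Why: Mukaiyama aldol‑type reaction of a silyl enol ether with an orthoester: enolisation can only go toward C5 (C1 is quaternary) and also masks the tertiary hydroxyl, the dimethoxycarbenium ion should add to C5 anti to the adjacent C4 silyloxy group (trans, also the thermodynamic arrangement), and methanolic acid removes the tertiary TMS ether.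

Step 13
Reactants: 17 azido keto acetal
Product: 19 tert‑butyl [2‑[(tert‑butyldimethylsilyl)oxy]‑3‑(dimethoxymethyl)‑5‑ethynyl‑5‑hydroxy‑4‑oxocyclohexyl]carbamate, via amine 18 (not isolated)
Conditions: PMe3, THF/H2O, rt; then Boc2O, NaHCO3, rt
Reagents that add atoms: di‑tert‑butyl dicarbonate, CC(C)(C)OC(=O)OC(=O)OC(C)(C)C
Why: Staudinger reduction of the azide followed by carbamate formation; the amine is acylated far faster than the tertiary alcohol.

Step 14
Reactants: 19 keto carbamate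
Product: 20 tert‑butyl [2‑[(tert‑butyldimethylsilyl)oxy]‑3‑(dimethoxymethyl)‑5‑ethynyl‑4,5‑dihydroxycyclohexyl]carbamate (C9–OH trans to C1–OH, cis to the C5 substituent)
Conditions: Me4NBH(OAc)3, MeCN/AcOH, −30 to 0 °C
Reagents that add atoms: none
Why: Hydroxyl‑directed (Evans–Saksena type) reduction: the tertiary C1 hydroxyl, the only free hydroxyl, exchanges onto boron and delivers hydride intramolecularly to the lower face of the C9 ketone, which should give the anti (trans) 1,2‑diol with the C9 hydroxyl cis to the C5 substituent.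

Step 15
Reactants: 20 ethynyl diol
Product: 21 tert‑butyl [2‑[(tert‑butyldimethylsilyl)oxy]‑3‑(dimethoxymethyl)‑4,5‑dihydroxy‑5‑(iodoethynyl)cyclohexyl]carbamate
Conditions: NIS, AgNO3 (10 mol%), acetone, rt, dark
Reagents that add atoms: N‑iodosuccinimide, O=C1CCC(=O)N1I
Why: Silver‑catalysed electrophilic iodination of the terminal alkyne gives the 1‑iodoalkyne.

Step 16
Reactants: 21 iodoalkyne
Product: 22 tert‑butyl [2‑[(tert‑butyldimethylsilyl)oxy]‑3‑(dimethoxymethyl)‑4,5‑dihydroxy‑5‑[(Z)‑2‑iodoethenyl]cyclohexyl]carbamate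
Conditions: 2‑nitrobenzenesulfonohydrazide, Et3N, THF/i‑PrOH, rt
Reagents that add atoms: none
Why: Diimide reduction: concerted syn transfer of two hydrogens from diazene to the iodoalkyne gives the Z‑iodoalkene without touching the C–I bond, carbamate or acetal.

Step 17
Reactants: 22 acetal
Product: 23 tert‑butyl [2‑[(tert‑butyldimethylsilyl)oxy]‑3‑formyl‑4,5‑dihydroxy‑5‑[(Z)‑2‑iodoethenyl]cyclohexyl]carbamate (C5–CHO cis to C9–OH, trans to C4–O)
Conditions: PPTS (20 mol%), acetone/H2O, 45 °C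
Reagents that add atoms: water, O
Why: Mild acid‑catalysed acetal hydrolysis should keep the TBS ether, the Boc group and the alkenyl iodide and avoid epimerisation at C5 or beta‑elimination.

Step 18
Reactants: 23 ring‑A iodoalkenyl aldehyde
Product: 24 tert‑butyl [4‑[(tert‑butyldimethylsilyl)oxy]‑1,6,9‑trihydroxybicyclo[3.3.1]non‑7‑en‑3‑yl]carbamate (C6–OH syn to C9)
Conditions: CrCl2 (8 equiv), NiCl2 (2 mol%), degassed DMSO/THF, 0.005 M, rt; aq. NH4Cl
Reagents that add atoms: none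
Why: Intramolecular Nozaki–Hiyama–Kishi reaction: zerovalent nickel, formed from NiCl2 by CrCl2, inserts into the C7–I bond with retention and transmetallation gives a Z‑alkenyl species of trivalent chromium that adds to the C5 formyl group; the closest known reaction type is the Ni/Cr‑mediated cyclisation of iodoalkenyl aldehydes to cyclic allylic alcohols. Ring B closes by a 6‑exo‑trig addition from the chair of ring A in which the C1 alkenyl and C5 formyl arms are both axial, and only the Z geometry fixed in step 16 lets C7 reach C6. The new stereocentre C6 is controlled by chelation: the C9 hydroxyl, equatorial on ring A and gauche to the formyl group after step 14, binds the same chromium as the aldehyde oxygen in a six‑membered chelate, so this oxygen is held over C9 on the convex face and should end axial on ring B, syn to C9. The step needs aldehyde chemoselectivity and this facial selectivity: the neutral organochromium reagent spares carbamate, silyl ether and free hydroxyls, and the cis C9‑OH/C5‑CHO relationship secures the face. High dilution suppresses intermolecular coupling.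

Step 19
Reactants: 24 bicyclic triol
Product: 25 tert‑butyl [4,6‑bis[(tert‑butyldimethylsilyl)oxy]‑1,9‑dihydroxybicyclo[3.3.1]non‑7‑en‑3‑yl]carbamate
Conditions: TBSOTf (1.05 equiv), 2,6‑lutidine, CH2Cl2, −78 °C
Reagents that add atoms: tert‑butyldimethylsilyl trifluoromethanesulfonate, CC(C)(C)[Si](C)(C)OS(=O)(=O)C(F)(F)F
Why: Silylation at low temperature should take the least hindered hydroxyl, the allylic secondary C6–OH, in preference to the C9–OH wedged between quaternary C1 and C5 and to the tertiary C1–OH.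

Step 20
Reactants: 25 diol
Product: 26 tert‑butyl [4,6‑bis[(tert‑butyldimethylsilyl)oxy]‑1‑hydroxy‑9‑oxobicyclo[3.3.1]non‑7‑en‑3‑yl]carbamate
Conditions: IBX, DMSO, rt
Reagents that add atoms: none
Why: IBX oxidation of the remaining secondary alcohol gives the bridging C9 ketone without cleaving the C1/C9 diol, helped by relief of 1,3‑diaxial strain at C9.

Step 21
Reactants: 26 Boc carbamate
Product: 27 3‑amino‑4,6‑bis[(tert‑butyldimethylsilyl)oxy]‑1‑hydroxybicyclo[3.3.1]non‑7‑en‑9‑one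
Conditions: TFA/CH2Cl2 1:4, 0 °C; aq. NaHCO3
Reagents that add atoms: none
Why: Acidolysis of the tert‑butyl carbamate (Boc removal) at 0 °C should leave the two secondary TBS ethers, and the C9 ketone has no enolisable alpha hydrogen (C1 quaternary, C5 bridgehead).

Step 22
Reactants: 28 δ‑valerolactone; 29 n‑pentyllithium
Product: 30 1‑hydroxydecan‑5‑one
Conditions: THF, −78 °C; aq. NH4Cl at −78 °C
Reagents that add atoms: none
Why: Addition of one equivalent of an alkyllithium to a lactone at −78 °C stops at the lithium hemiketal alkoxide, which gives the hydroxy ketone on work‑up.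

Step 23
Reactants: 30 hydroxy ketone
Product: 31 5‑oxodecanal
Conditions: DMP, NaHCO3, CH2Cl2, rt
Reagents that add atoms: none
Why: Dess–Martin oxidation of the primary alcohol of the open‑chain tautomer, into which the non‑oxidisable cyclic hemiketal drains.

Step 24
Reactants: 31 5‑oxodecanal; 32 tert‑butyl (triphenyl‑λ5‑phosphanylidene)acetate
Product: 33 tert‑butyl (E)‑7‑oxododec‑2‑enoate
Conditions: CH2Cl2, rt
Reagents that add atoms: none
Why: Wittig reaction of a stabilised ylide is selective for the aldehyde over the ketone and gives the E‑enoate.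

Step 25
Reactants: 33 tert‑butyl ester
Product: 34 (E)‑7‑oxododec‑2‑enoic acid
Conditions: TFA/CH2Cl2 1:3, rt
Reagents that add atoms: none
Why: Acidolysis of the tert‑butyl ester with loss of isobutene frees the acid without touching ketone or alkene.

Step 26
Reactants: 27 amine; 34 acid
Product: 35 (E)‑N‑[4,6‑bis[(tert‑butyldimethylsilyl)oxy]‑1‑hydroxy‑9‑oxobicyclo[3.3.1]non‑7‑en‑3‑yl]‑7‑oxododec‑2‑enamide
Conditions: EDC·HCl, HOAt, CH2Cl2/DMF, 0 °C to rt
Reagents that add atoms: none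
Why: Carbodiimide‑mediated amide coupling through the HOAt active ester; the primary amine reacts in preference to the tertiary hydroxyl.

Step 27
Reactants: 35 bis‑silyl ether
Product: 36 (E)‑N‑[1,4,6‑trihydroxy‑9‑oxobicyclo[3.3.1]non‑7‑en‑3‑yl]‑7‑oxododec‑2‑enamide
Conditions: HF·pyridine, pyridine/THF, 0 °C to rt
Reagents that add atoms: none
Why: Fluoride‑mediated desilylation under non‑basic conditions removes both TBS ethers and avoids retro‑aldol opening of the beta‑hydroxy ketone.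

Step 28
Reactants: 36 allylic alcohol
Product: 37 target
Conditions: VO(acac)2 (5 mol%), t‑BuOOH, CH2Cl2, 0 °C
Reagents that add atoms: tert‑butyl hydroperoxide, CC(C)(C)OO
Why: Hydroxyl‑directed vanadium‑catalysed epoxidation: the axial allylic C6 hydroxyl binds the vanadium peroxide and should deliver oxygen to C7=C8 on its own convex face (syn to C9), setting C7 and C8, while the electron‑poor enamide alkene is inert.

**Compound list**
1 | cyclohexa‑1,4‑diene | C1=CCC=CC1 | starting material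
2 | cis‑cyclohex‑4‑ene‑1,2‑diol (meso) | C1=CC[C@@H](O)[C@@H](O)C1 | intermediate
3 | (1S,6R)‑6‑[(tert‑butyldimethylsilyl)oxy]cyclohex‑3‑en‑1‑ol | C1=CC[C@@H](O[Si](C)(C)C(C)(C)C)[C@@H](O)C1 | intermediate
4 | tert‑butyl (1S,6R)‑6‑[(tert‑butyldimethylsilyl)oxy]cyclohex‑3‑en‑1‑yl carbonate | C1=CC[C@@H](O[Si](C)(C)C(C)(C)C)[C@@H](OC(=O)OC(C)(C)C)C1 | intermediate
5 | 6‑[(tert‑butyldimethylsilyl)oxy]‑8‑iodo‑2,4‑dioxabicyclo[3.3.1]nonan‑3‑one (three oxygens cis, iodine trans) | I[C@@H]1C[C@@H](O[Si](C)(C)C(C)(C)C)[C@@H]2C[C@H]1OC(=O)O2 | intermediate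
6 | 8‑azido‑6‑[(tert‑butyldimethylsilyl)oxy]‑2,4‑dioxabicyclo[3.3.1]nonan‑3‑one (all‑cis) | [N-]=[N+]=N[C@H]1C[C@@H](O[Si](C)(C)C(C)(C)C)[C@@H]2C[C@H]1OC(=O)O2 | intermediate
7 | 8‑azido‑6‑hydroxy‑2,4‑dioxabicyclo[3.3.1]nonan‑3‑one | [N-]=[N+]=N[C@H]1C[C@@H](O)[C@@H]2C[C@H]1OC(=O)O2 | intermediate
8 | 8‑azido‑2,4‑dioxabicyclo[3.3.1]nonane‑3,6‑dione | [N-]=[N+]=N[C@H]1CC(=O)[C@@H]2C[C@H]1OC(=O)O2 | intermediate
9 | ethynylmagnesium bromide | C#C[Mg]Br | starting material
10 | 8‑azido‑6‑ethynyl‑6‑hydroxy‑2,4‑dioxabicyclo[3.3.1]nonan‑3‑one (C1–OH cis to C9–O, C4–O, C3–N) | [N-]=[N+]=N[C@H]1C[C@@](C#C)(O)[C@@H]2C[C@H]1OC(=O)O2 | intermediate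
11 | sodium alkoxide of 5‑azido‑3a‑ethynyl‑6‑hydroxyhexahydro‑1,3‑benzodioxol‑2‑one (C1/C9 carbonate, C4–ONa) | [N-]=[N+]=N[C@H]1C[C@@]2(C#C)OC(=O)O[C@H]2C[C@H]1[O-].[Na+] | intermediate (not isolated)
12 | 5‑azido‑6‑[(tert‑butyldimethylsilyl)oxy]‑3a‑ethynylhexahydro‑1,3‑benzodioxol‑2‑one | [N-]=[N+]=N[C@H]1C[C@@]2(C#C)OC(=O)O[C@H]2C[C@H]1O[Si](C)(C)C(C)(C)C | intermediate
13 | 5‑azido‑4‑[(tert‑butyldimethylsilyl)oxy]‑1‑ethynylcyclohexane‑1,2‑diol (all heteroatoms cis) | [N-]=[N+]=N[C@H]1C[C@@](C#C)(O)[C@@H](O)C[C@H]1O[Si](C)(C)C(C)(C)C | intermediate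
14 | 4‑azido‑5‑[(tert‑butyldimethylsilyl)oxy]‑2‑ethynyl‑2‑hydroxycyclohexan‑1‑one | [N-]=[N+]=N[C@H]1C[C@@](C#C)(O)C(=O)C[C@H]1O[Si](C)(C)C(C)(C)C | intermediate
15 | bis(trimethylsilyl) derivative of 14 (C1–OTMS, C9 trimethylsilyl enol ether toward C5) | [N-]=[N+]=N[C@H]1C[C@@](C#C)(O[Si](C)(C)C)C(O[Si](C)(C)C)=C[C@H]1O[Si](C)(C)C(C)(C)C | intermediate (not isolated)
16 | 4‑azido‑5‑[(tert‑butyldimethylsilyl)oxy]‑6‑(dimethoxymethyl)‑2‑ethynyl‑2‑[(trimethylsilyl)oxy]cyclohexan‑1‑one | [N-]=[N+]=N[C@H]1C[C@@](C#C)(O[Si](C)(C)C)C(=O)[C@H](C(OC)OC)[C@H]1O[Si](C)(C)C(C)(C)C | intermediate (not isolated)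
17 | 4‑azido‑5‑[(tert‑butyldimethylsilyl)oxy]‑6‑(dimethoxymethyl)‑2‑ethynyl‑2‑hydroxycyclohexan‑1‑one | [N-]=[N+]=N[C@H]1C[C@@](C#C)(O)C(=O)[C@H](C(OC)OC)[C@H]1O[Si](C)(C)C(C)(C)C | intermediate
18 | 4‑amino‑5‑[(tert‑butyldimethylsilyl)oxy]‑6‑(dimethoxymethyl)‑2‑ethynyl‑2‑hydroxycyclohexan‑1‑one | N[C@H]1C[C@@](C#C)(O)C(=O)[C@H](C(OC)OC)[C@H]1O[Si](C)(C)C(C)(C)C | intermediate (not isolated)
19 | tert‑butyl [2‑[(tert‑butyldimethylsilyl)oxy]‑3‑(dimethoxymethyl)‑5‑ethynyl‑5‑hydroxy‑4‑oxocyclohexyl]carbamate | CC(C)(C)OC(=O)N[C@H]1C[C@@](C#C)(O)C(=O)[C@H](C(OC)OC)[C@H]1O[Si](C)(C)C(C)(C)C | intermediate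
20 | tert‑butyl [2‑[(tert‑butyldimethylsilyl)oxy]‑3‑(dimethoxymethyl)‑5‑ethynyl‑4,5‑dihydroxycyclohexyl]carbamate (C9–OH trans to C1–OH) | CC(C)(C)OC(=O)N[C@H]1C[C@@](C#C)(O)[C@H](O)[C@H](C(OC)OC)[C@H]1O[Si](C)(C)C(C)(C)C | intermediate
21 | tert‑butyl [2‑[(tert‑butyldimethylsilyl)oxy]‑3‑(dimethoxymethyl)‑4,5‑dihydroxy‑5‑(iodoethynyl)cyclohexyl]carbamate | CC(C)(C)OC(=O)N[C@H]1C[C@@](C#CI)(O)[C@H](O)[C@H](C(OC)OC)[C@H]1O[Si](C)(C)C(C)(C)C | intermediate
22 | tert‑butyl [2‑[(tert‑butyldimethylsilyl)oxy]‑3‑(dimethoxymethyl)‑4,5‑dihydroxy‑5‑[(Z)‑2‑iodoethenyl]cyclohexyl]carbamate | CC(C)(C)OC(=O)N[C@H]1C[C@@](/C=C\I)(O)[C@H](O)[C@H](C(OC)OC)[C@H]1O[Si](C)(C)C(C)(C)C | intermediate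
23 | tert‑butyl [2‑[(tert‑butyldimethylsilyl)oxy]‑3‑formyl‑4,5‑dihydroxy‑5‑[(Z)‑2‑iodoethenyl]cyclohexyl]carbamate (key‑step precursor) | CC(C)(C)OC(=O)N[C@H]1C[C@@](/C=C\I)(O)[C@H](O)[C@H](C=O)[C@H]1O[Si](C)(C)C(C)(C)C | intermediate
24 | tert‑butyl [4‑[(tert‑butyldimethylsilyl)oxy]‑1,6,9‑trihydroxybicyclo[3.3.1]non‑7‑en‑3‑yl]carbamate (key‑step product) | CC(C)(C)OC(=O)N[C@H]1C[C@@]2(O)[C@H](O)[C@H]([C@H](O)C=C2)[C@H]1O[Si](C)(C)C(C)(C)C | intermediate
25 | tert‑butyl [4,6‑bis[(tert‑butyldimethylsilyl)oxy]‑1,9‑dihydroxybicyclo[3.3.1]non‑7‑en‑3‑yl]carbamate | CC(C)(C)OC(=O)N[C@H]1C[C@@]2(O)[C@H](O)[C@H]([C@H](O[Si](C)(C)C(C)(C)C)C=C2)[C@H]1O[Si](C)(C)C(C)(C)C | intermediate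
26 | tert‑butyl [4,6‑bis[(tert‑butyldimethylsilyl)oxy]‑1‑hydroxy‑9‑oxobicyclo[3.3.1]non‑7‑en‑3‑yl]carbamate | CC(C)(C)OC(=O)N[C@H]1C[C@@]2(O)C(=O)[C@H]([C@H](O[Si](C)(C)C(C)(C)C)C=C2)[C@H]1O[Si](C)(C)C(C)(C)C | intermediate
27 | 3‑amino‑4,6‑bis[(tert‑butyldimethylsilyl)oxy]‑1‑hydroxybicyclo[3.3.1]non‑7‑en‑9‑one | N[C@H]1C[C@@]2(O)C(=O)[C@H]([C@H](O[Si](C)(C)C(C)(C)C)C=C2)[C@H]1O[Si](C)(C)C(C)(C)C | intermediate
28 | δ‑valerolactone | O=C1CCCCO1 | starting material
29 | n‑pentyllithium | [Li]CCCCC | starting material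
30 | 1‑hydroxydecan‑5‑one | CCCCCC(=O)CCCCO | intermediate
31 | 5‑oxodecanal | CCCCCC(=O)CCCC=O | intermediate
32 | tert‑butyl (triphenyl‑λ5‑phosphanylidene)acetate | CC(C)(C)OC(=O)C=P(c1ccccc1)(c1ccccc1)c1ccccc1 | starting material
33 | tert‑butyl (E)‑7‑oxododec‑2‑enoate | CCCCCC(=O)CCC/C=C/C(=O)OC(C)(C)C | intermediate
34 | (E)‑7‑oxododec‑2‑enoic acid | CCCCCC(=O)CCC/C=C/C(=O)O | intermediate
35 | (E)‑N‑[4,6‑bis[(tert‑butyldimethylsilyl)oxy]‑1‑hydroxy‑9‑oxobicyclo[3.3.1]non‑7‑en‑3‑yl]‑7‑oxododec‑2‑enamide | CCCCCC(=O)CCC/C=C/C(=O)N[C@H]1C[C@@]2(O)C(=O)[C@H]([C@H](O[Si](C)(C)C(C)(C)C)C=C2)[C@H]1O[Si](C)(C)C(C)(C)C | intermediate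
36 | (E)‑N‑[1,4,6‑trihydroxy‑9‑oxobicyclo[3.3.1]non‑7‑en‑3‑yl]‑7‑oxododec‑2‑enamide | CCCCCC(=O)CCC/C=C/C(=O)N[C@H]1C[C@@]2(O)C(=O)[C@H]([C@H](O)C=C2)[C@H]1O | intermediate
37 | target | CCCCCC(=O)CCC/C=C/C(=O)N[C@H]1C[C@@]2(O)C(=O)[C@H]([C@H](O)[C@@H]3O[C@@H]32)[C@H]1O | target

**Totals**
Total step count: 28. Longest linear sequence: 24 steps (steps 1–21 and 26–28).

**Steps most likely to fail**

Step 18 (ring B closure). What may go wrong: poor facial selectivity in the addition to the formyl group, for example if the C9 hydroxyl does not hold the aldehyde oxygen, so that the C6 epimer predominates. Fallback: set out from 23 and accept the epimeric closure product, tert‑butyl [4‑[(tert‑butyldimethylsilyl)oxy]‑1,6,9‑trihydroxybicyclo[3.3.1]non‑7‑en‑3‑yl]carbamate with C6–OH anti to C9, F1. Its allylic C6 carbinol would be inverted by a Mitsunobu reaction with 4‑nitrobenzoic acid (PPh3, DIAD, THF, 0 °C). The hindered C9 and tertiary C1 hydroxyls should not react, and SN2 attack at C6 comes from the convex face. This gives the C6 4‑nitrobenzoate with the required configuration, F2, and methanolysis (K2CO3, MeOH, 0 °C) returns to the route at 24.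

Step 12 (C5 dimethoxymethylation). What may go wrong: Lewis‑acid ionisation of the allylic C4 silyloxy group of the enol ether (loss of the C4 oxygen toward an enone) competing with C–C bond formation. Fallback: set out from 14, prepare the same enol ether 15, and treat it without any Lewis acid with preformed 1,3‑dithian‑2‑ylium tetrafluoroborate (CH2Cl2, −78 °C, methanol quench). This should give 4‑azido‑5‑[(tert‑butyldimethylsilyl)oxy]‑6‑(1,3‑dithian‑2‑yl)‑2‑ethynyl‑2‑hydroxycyclohexan‑1‑one F3. Exchange of the dithiane for the dimethyl acetal with PhI(OCOCF3)2 in methanol returns to the route at 17.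

Step 5 (azide displacement). What may go wrong: E2 loss of HI toward C2 (the axial iodide is antiperiplanar to an axial C2 hydrogen) outrunning substitution at the hindered secondary carbon. Fallback: set out from 4 and epoxidise the alkene with mCPBA on the face anti to the two oxygen substituents, giving tert‑butyl 5‑[(tert‑butyldimethylsilyl)oxy]‑7‑oxabicyclo[4.1.0]heptan‑4‑yl carbonate F4. BF3·OEt2 (CH2Cl2, −40 °C) should then let the Boc carbonate open the epoxide at C4 with loss of isobutene, giving 6‑[(tert‑butyldimethylsilyl)oxy]‑8‑hydroxy‑2,4‑dioxabicyclo[3.3.1]nonan‑3‑one with C3–OH trans to C4–O, F5. Its trifluoromethanesulfonate F6 (Tf2O, pyridine, −20 °C) would be displaced by Bu4NN3 at −20 °C, where substitution of a triflate is much faster than elimination, and this returns to the route at 6.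

**Further compounds**
F1 | step 18 | tert‑butyl [4‑[(tert‑butyldimethylsilyl)oxy]‑1,6,9‑trihydroxybicyclo[3.3.1]non‑7‑en‑3‑yl]carbamate, C6 epimer of 24 | CC(C)(C)OC(=O)N[C@H]1C[C@@]2(O)[C@H](O)[C@H]([C@@H](O)C=C2)[C@H]1O[Si](C)(C)C(C)(C)C
F2 | step 18 | C6 4‑nitrobenzoate of 24 | CC(C)(C)OC(=O)N[C@H]1C[C@@]2(O)[C@H](O)[C@H]([C@H](OC(=O)c3ccc(cc3)[N+](=O)[O-])C=C2)[C@H]1O[Si](C)(C)C(C)(C)C
F3 | step 12 | 4‑azido‑5‑[(tert‑butyldimethylsilyl)oxy]‑6‑(1,3‑dithian‑2‑yl)‑2‑ethynyl‑2‑hydroxycyclohexan‑1‑one | [N-]=[N+]=N[C@H]1C[C@@](C#C)(O)C(=O)[C@H](C2SCCCS2)[C@H]1O[Si](C)(C)C(C)(C)C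
F4 | step 5 | tert‑butyl 5‑[(tert‑butyldimethylsilyl)oxy]‑7‑oxabicyclo[4.1.0]heptan‑4‑yl carbonate (epoxide anti to both oxygens) | O1[C@@H]2C[C@@H](O[Si](C)(C)C(C)(C)C)[C@@H](OC(=O)OC(C)(C)C)C[C@H]12
F5 | step 5 | 6‑[(tert‑butyldimethylsilyl)oxy]‑8‑hydroxy‑2,4‑dioxabicyclo[3.3.1]nonan‑3‑one (C3–OH trans to C4–O) | O[C@@H]1C[C@@H](O[Si](C)(C)C(C)(C)C)[C@@H]2C[C@H]1OC(=O)O2
F6 | step 5 | trifluoromethanesulfonate of F5 | O=S(=O)(O[C@@H]1C[C@@H](O[Si](C)(C)C(C)(C)C)[C@@H]2C[C@H]1OC(=O)O2)C(F)(F)F
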